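1. If I want the plateau of this flask, I count target against the smaller charge, the limiting reagent, and not against the starting material.

| flask | starting material | reagent | remark | time |
|---|---|---|---|---|
| cedar | 0.10 M | 0.040 M | run made earlier |  |
| larch | 0.10 M | 0.090 M | run made earlier |  |
| maple | 0.050 M | 0.060 M | run made earlier |  |
| flask | 0.10 M | 0.0600 M |  | 4.0 h |

| run | time / h | target / % | side product A / % |
|---|---|---|---|
| cedar | 0.667 | 14 | 9 |
| cedar | 1.33 | 15 | 9 |
| cedar | 2.00 | 15 | 11 |
| cedar | 2.50 | 16 | 12 |
| cedar | 3.00 | 14 | 11 |
| cedar | 4.00 | 13 | 9 |
| larch | 0.667 | 30 | 21 |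
| larch | 1.33 | 30 | 23 |
| larch | 2.00 | 29 | 23 |
| larch | 2.50 | 30 | 21 |
| larch | 3.00 | 31 | 22 |
| larch | 4.00 | 31 | 23 |
| maple | 0.333 | 30 | 21 |
| maple | 1.00 | 36 | 25 |
| maple | 2.00 | 33 | 26 |
| maple | 3.00 | 35 | 28 |
| maple | 4.00 | 34 | 26 |

(standard deviation of a reading: 1.5 percentage points)

- ratio of target to side product A at 30 s
- ratio of target to side product A at 4.0 h
- which of target and side product A there is more of at 4.0 h

- a reading or a percentage of target counts all its forms, free or not

2. Cedar and larch hold less reagent than starting material; maple holds less starting material than reagent. I average the plateau readings, leaving out maple's first, still-rising one, and divide [target] by the smaller charge. That reads 36.3% in cedar, 33.5% in larch and 34.5% in maple. Their mean, 34.8%, is the plateau share: target at the plateau per unit of the smaller charge. Side product A, reckoned the same way, reads 25.4%.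

3. Maple looks nearly the same, with the same reagent charge, but this flask has twice its starting material. That swaps the smaller charge: here reagent, at 0.0600 M, is less than starting material. If the two are used one to one, 40.0% of the starting material stays. So I expect [target] of 0.0209 M against the 0.0173 M read in maple, yet a lower percentage: 20.9% of target and 15.3% of side product A, a late ratio of 1.37. The share says nothing about the early ratio.

4. The forecast gives 1.4 early, 1.35 late, and target ahead, noting “The 30 s ratio is unobserved”.

5. The flask gives 0.642 at 30 s, 1.38 at 4.0 h, and target ahead, 20.8% against 15.0%.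

    starting material + reagent ⇌ intermediate A (K = 2.60 L mol⁻¹, k = 0.0870 L mol⁻¹ s⁻¹)
    starting material + reagent ⇌ intermediate B (K = 22.8 L mol⁻¹, k = 0.309 L mol⁻¹ s⁻¹)
    intermediate A → side product A (k = 0.0190 s⁻¹)
    intermediate B ⇌ intermediate C (K = 1.30, k = 0.0121 s⁻¹)
    intermediate B → target (k = 0.00275 s⁻¹)
    intermediate C → side product B (k = 0.00335 s⁻¹)
    crystals ⇌ target, rate k7*(cs7 - [target]) while solid is left; crystals form when [target] > cs7 (solubility = 0.0970 M, k = 1.10 s⁻¹)

Taken alone, the step from intermediate A to side product A has a half-life of 36.5 s, shorter than the 252 s of intermediate B going to target. Target draws level with side product A in this flask at 0.0422 h, well before 4.0 h. The neighbour charged with 0.25 M of starting material has the same reagent, so the share gives 8.35% of target, and that flask holds 8.31%.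

(Readings and results were generated by integration for an exercise; the scatter is artificial.)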